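## Retrosynthetic overview

1. Skeleton: the linear tetraketide of alkylresorcinol/sorgoleone-type biosynthesis (C18 fatty-acyl starter plus three acetate units). It is assembled from 4-methoxy-6-methyl-2H-pyran-2-one 1 (a masked, already O-methylated triacetic acid) and stearoyl chloride 2, through dienolate 3, to the pyrone-masked tetraketide 4.
2. Only ring formed (the benzene ring, made once; the pyranone ring of 1 is bought and opened): 4 is unmasked to the open tetraketide acid 5. Its C2-to-C7 aldol condensation gives resorcylic acid 6, and loss of CO2 gives methoxyphenol 7.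
3. C–O disconnections at the two ring carbons flanking the chain: para-oxidation of 7 to quinone 8, acetoxylation next to the chain (triacetate 9), then hydroxyhydroquinone 10 autoxidises to Irisoquin B 11.

Assumption: the SMILES is read as an n-heptadecyl (C17) chain, C24H40O4; the molecule has no stereocentre, so there is no enantiomer to select and no stereocontrol is needed.

## Route

Step 1
Reactants: 1 4-methoxy-6-methyl-2H-pyran-2-one; 2 octadecanoyl chloride (stearoyl chloride)
Product: 4 4-methoxy-6-(2-oxononadecyl)-2H-pyran-2-one, via lithiated pyrone 3 (not isolated)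
Conditions: 1 (2.2 equiv), LiN(SiMe3)2 (2.2 equiv), THF, −78 °C; then 2 (1.0 equiv) dropwise, −78 → −30 °C; sat. aq. NH4Cl
Reagents that add atoms: none
Why: The 6-methyl group is the vinylogous α-position of the lactone, so the amide base gives the extended dienolate 3, which is C-acylated at the exocyclic carbon by the acid chloride (Claisen-type acylation of a vinylogous enolate); the second equivalent of 3 removes the acidic proton of 4 and so prevents double acylation; no stereocentre is formed.

Step 2
Reactants: 4 4-methoxy-6-(2-oxononadecyl)-2H-pyran-2-one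
Product: 7 3-heptadecyl-5-methoxyphenol, via open-chain tetraketide acid 5 (not isolated), via resorcylic acid 6 (not isolated)
Conditions: 2 M aq. KOH (6 equiv), 1,4-dioxane, Ar, 60 °C; then conc. HCl to pH 1, reflux
Reagents that add atoms: none
Why: Proposed new method: hydroxide opens the lactone (attack at the lactone carbonyl, or E1cB through the acyl ketene) to the dienolate of 5; its enol-ether carbon C2 (the γ-carbon of the C5 enolate) adds to the C7 ketone in a six-ring aldol, dehydration and tautomerisation give arene 6, and ipso-protonation of this ortho-methoxy, para-hydroxy, ortho-alkyl benzoic acid in hot acid expels CO2, leaving the methyl ether on the former pyrone C4 oxygen and the ring oxygen as the phenol; the closest known reactions are the base-induced ring-opening/aldol cyclisation of 6-(2-oxoalkyl)-4-hydroxy-2-pyranones and free 3,5,7-triketo acids to resorcylic acids (Collie-type polyketide aldol) and their decarboxylation to 5-alkylresorcinols, and the step copies the decarboxylative C2–C7 aldol of alkylresorcinol synthases; alcohol-free aqueous base is used so that only the carboxylate forms and the competing Claisen mode is closed; no stereocentre is formed.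

Step 3
Reactants: 7 3-heptadecyl-5-methoxyphenol
Product: 8 2-heptadecyl-6-methoxy-1,4-benzoquinone
Conditions: K2[ON(SO3)2] (2.5 equiv), aq. KH2PO4, methyltrioctylammonium chloride (cat.), CH2Cl2/H2O, 20 °C
Reagents that add atoms: potassium nitrosodisulfonate, [K+].[K+].[O]N(S(=O)(=O)[O-])S(=O)(=O)[O-]
Why: Teuber oxidation, in which one nitrosodisulfonate radical abstracts the phenolic hydrogen and a second couples at the free para carbon (between OMe and the chain) and then leaves as imidodisulfonate, giving the para-quinone regiospecifically as for the lower homologues (3-methoxy-5-methylphenol, the pentyl phenol that gives primin).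

Step 4
Reactants: 8 2-heptadecyl-6-methoxy-1,4-benzoquinone
Product: 9 3-heptadecyl-5-methoxybenzene-1,2,4-triyl triacetate
Conditions: Ac2O, H2SO4 (cat.), 20 → 40 °C; then ice-water
Reagents that add atoms: acetic anhydride, CC(=O)OC(C)=O
Why: Thiele–Winter acetoxylation, in which acetate adds 1,4 to the enone whose carbonyl is not deactivated by the methoxy group, that is at the free carbon next to the chain and para to OMe (the same orientation as with 2-methoxybenzoquinone), and the resulting hydroquinone is acetylated; the methoxy-bearing double bond is a vinylogous ester and is left alone.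

Step 5
Reactants: 9 3-heptadecyl-5-methoxybenzene-1,2,4-triyl triacetate
Product: 11 Irisoquin B (3-heptadecyl-2-hydroxy-5-methoxy-1,4-benzoquinone), via hydroxyhydroquinone 10 (not isolated)
Conditions: HCl (cat.), MeOH/THF, 60 °C, Ar; evaporate; then air, EtOAc/aq. NaH2PO4–Na2HPO4 buffer (pH 7), 20 °C
Reagents that add atoms: none
Why: Acid-catalysed transesterification frees triol 10, the counterpart of the dihydroquinone of sorgoleone-type biosynthesis, which autoxidises in air to the 2-hydroxy-1,4-quinone (the stable tautomer); methanol is removed before air is admitted so that the acidic hydroxyquinone is not O-methylated.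

## Compound list

1 | 4-methoxy-6-methyl-2H-pyran-2-one | COC1=CC(=O)OC(C)=C1 | starting material
2 | octadecanoyl chloride (stearoyl chloride) | CCCCCCCCCCCCCCCCCC(Cl)=O | starting material
3 | lithium dienolate of 1, drawn as [(4-methoxy-2-oxo-2H-pyran-6-yl)methyl]lithium | [Li]CC1=CC(OC)=CC(=O)O1 | intermediate
4 | 4-methoxy-6-(2-oxononadecyl)-2H-pyran-2-one | CCCCCCCCCCCCCCCCCC(=O)CC1=CC(OC)=CC(=O)O1 | intermediate
5 | (2E)-3-methoxy-5,7-dioxotetracos-2-enoic acid (present as its potassium enolate/carboxylate) | CCCCCCCCCCCCCCCCCC(=O)CC(=O)C/C(OC)=C\C(O)=O | intermediate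
6 | 2-heptadecyl-4-hydroxy-6-methoxybenzoic acid | CCCCCCCCCCCCCCCCCc1cc(O)cc(OC)c1C(O)=O | intermediate
7 | 3-heptadecyl-5-methoxyphenol | CCCCCCCCCCCCCCCCCc1cc(O)cc(OC)c1 | intermediate
8 | 2-heptadecyl-6-methoxy-1,4-benzoquinone (2-heptadecyl-6-methoxycyclohexa-2,5-diene-1,4-dione) | CCCCCCCCCCCCCCCCCC1=CC(=O)C=C(OC)C1=O | intermediate
9 | 3-heptadecyl-5-methoxybenzene-1,2,4-triyl triacetate | CCCCCCCCCCCCCCCCCc1c(OC(C)=O)c(OC(C)=O)cc(OC)c1OC(C)=O | intermediate
10 | 3-heptadecyl-5-methoxybenzene-1,2,4-triol | CCCCCCCCCCCCCCCCCc1c(O)c(O)cc(OC)c1O | intermediate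
11 | Irisoquin B, 3-heptadecyl-2-hydroxy-5-methoxycyclohexa-2,5-diene-1,4-dione (achiral) | CCCCCCCCCCCCCCCCCC1=C(O)C(=O)C=C(OC)C1=O | target
12 | 4-hydroxy-6-methyl-2H-pyran-2-one (triacetic acid lactone; used only in the fallback to step 2) | CC1=CC(O)=CC(=O)O1 | starting material

## Step count and risks

Total step count: 5. Longest linear sequence: 5 steps (1 + 2 → 4 → 7 → 8 → 9 → 11).

Most likely to fail, first: step 2. Hydroxide may strip the methyl ether, the methoxy dienolate may cyclise sluggishly, or unreacted 5 may close to a 4-pyranone on acidification. The fallback sets out from 2 and comes back to the route at 7. The dianion of commercial 4-hydroxy-6-methyl-2H-pyran-2-one 12 (LiN(iPr)2, THF, −78 → 0 °C, dianion in excess) is acylated at its 6-methyl carbon by 2 to give 4-hydroxy-6-(2-oxononadecyl)-2H-pyran-2-one F1. Aqueous KOH, then acidification and heating, converts F1 by the precedented ring-opening, C2–C7 aldol and decarboxylation of the free 4-hydroxy series into 5-heptadecylbenzene-1,3-diol F2. F2 is symmetric, so mono-O-methylation (Me2SO4, 1.0 equiv, K2CO3, acetone, unreacted F2 recycled) can only give 7; the O-methyl group is thus placed after ring formation instead of before it.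

Second: step 1. The product enolate may be O-acylated or acylated twice, or the acid chloride may be consumed by proton transfer. The fallback sets out from 2 and comes back at 4. Compound 2 is reduced to octadecanal F3 (LiAlH(OtBu)3, THF, −78 °C). Dienolate 3 (1 equiv, made from 1 as in step 1) adds to it in a vinylogous aldol reaction to give racemic 6-(2-hydroxynonadecyl)-4-methoxy-2H-pyran-2-one F4, which cannot react a second time. Dess–Martin periodinane (CH2Cl2, 20 °C) oxidises F4 to 4.

Third: step 4. The carbon to be acetoxylated is flanked by the long chain and the quinone is electron-rich, so the acid-catalysed addition may be slow or give some of the regioisomer. The fallback sets out from 8 and comes back at 11, bypassing 9 and 10. Nucleophilic epoxidation (30% H2O2, cat. Na2CO3, THF/H2O, 0 °C) takes the electron-poor, alkyl-substituted double bond, either sense of hydroperoxide attack giving the same racemic cis-1-heptadecyl-3-methoxy-7-oxabicyclo[4.1.0]hept-3-ene-2,5-dione F5. Cold conc. H2SO4 then isomerises this epoxy-enedione to the hydroxyquinone (the rearrangement that turns 2-methylnaphthoquinone oxide into phthiocol). Only the hydrogen-bearing epoxide carbon can keep the oxygen, so 11 is the sole regiochemical outcome.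

Further compounds
F1 | step 2 | 4-hydroxy-6-(2-oxononadecyl)-2H-pyran-2-one | CCCCCCCCCCCCCCCCCC(=O)CC1=CC(O)=CC(=O)O1
F2 | step 2 | 5-heptadecylbenzene-1,3-diol | CCCCCCCCCCCCCCCCCc1cc(O)cc(O)c1
F3 | step 1 | octadecanal | CCCCCCCCCCCCCCCCCC=O
F4 | step 1 | rac-6-(2-hydroxynonadecyl)-4-methoxy-2H-pyran-2-one | CCCCCCCCCCCCCCCCCC(O)CC1=CC(OC)=CC(=O)O1
F5 | step 4 | rac-cis-1-heptadecyl-3-methoxy-7-oxabicyclo[4.1.0]hept-3-ene-2,5-dione (one enantiomer drawn) | CCCCCCCCCCCCCCCCC[C@@]12O[C@@H]1C(=O)C=C(OC)C2=O
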